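**Strategy**

The propane bridge (Cα on ring A, Cβ, Cγ on C6 of the chromene, ring B) is cut at Cβ–Cγ. Cα is ortho to the C3 hydroxyl of the resorcinol ring A, so it can be carried as a ketone that makes Cβ nucleophilic and is erased afterwards by reduction through an ortho-quinone methide. The key step is thus a Claisen–Schmidt condensation of a ring A methyl ketone with the fully substituted chromene-6-carbaldehyde, which unites both halves as a chalcone in one operation. Conjugate reduction, deoxygenation and a last aromatic Claisen shift of an O-prenyl group to C6 of ring A finish a protecting-group-free route.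

Key step: step 5

Remark: 2-bromo-4,5-dihydroxybenzaldehyde (4) is taken as a catalogue compound; the target has no stereocentre, so only the E geometry of the transient chalcone is defined.

**Route**

Step 1
Reactants: 1 2,4-dihydroxyacetophenone; 2 prenyl bromide (1-bromo-3-methylbut-2-ene)
Product: 3 1-[2-hydroxy-4-(3-methylbut-2-en-1-yloxy)phenyl]ethanone
Conditions: K2CO3 (1.2 equiv), acetone, reflux
Reagents that add atoms: prenyl bromide (2), CC(C)=CCBr
Why: Williamson ether synthesis: the C2 hydroxyl is tied up in a hydrogen bond to the acetyl oxygen, so carbonate deprotonates and alkylates only the C4 hydroxyl.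

Step 2
Reactants: 4 2-bromo-4,5-dihydroxybenzaldehyde; 5 3-chloro-3-methylbut-1-yne
Product: 6 2-bromo-5-hydroxy-4-(2-methylbut-3-yn-2-yloxy)benzaldehyde
Conditions: K2CO3 (1.1 equiv), KI (cat.), CuI (cat.), DMF, 60 °C
Reagents that add atoms: 3-chloro-3-methylbut-1-yne (5), C#CC(C)(C)Cl
Why: Williamson-type O-propargylation: the hydroxyl para to the formyl group is the more acidic one, so one equivalent of carbonate gives its phenoxide, which captures the copper-activated tertiary propargylic chloride at O4.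

Step 3
Reactants: 6 2-bromo-5-hydroxy-4-(2-methylbut-3-yn-2-yloxy)benzaldehyde
Product: 8 5-bromo-8-hydroxy-2,2-dimethyl-2H-chromene-6-carbaldehyde, via allenylphenol 7 (not isolated)
Conditions: N,N-diethylaniline, 190 °C, Ar
Reagents that add atoms: none
Why: Aromatic propargyl Claisen rearrangement to allenylphenol 7 followed by 1,5-hydrogen shift and oxa-6π electrocyclisation: C3 is the only free position ortho to the ether oxygen, so the pyran ring can close in one direction only.

Step 4
Reactants: 8 5-bromo-8-hydroxy-2,2-dimethyl-2H-chromene-6-carbaldehyde; 9 prenylboronic acid pinacol ester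
Product: 10 8-hydroxy-2,2-dimethyl-5-(3-methylbut-2-en-1-yl)-2H-chromene-6-carbaldehyde
Conditions: Pd-PEPPSI-IPent (cat.), aq KOH (3 equiv), THF, 65 °C
Reagents that add atoms: prenylboronic acid pinacol ester (9), CC(C)=CCB1OC(C)(C)C(C)(C)O1
Why: Suzuki–Miyaura coupling of an aryl bromide with an allylic boronate: the ortho formyl group assists oxidative addition and the bulky NHC ligand should force reductive elimination at the unsubstituted allyl terminus, giving the linear prenyl group.

Step 5
Reactants: 3 1-[2-hydroxy-4-(3-methylbut-2-en-1-yloxy)phenyl]ethanone; 10 8-hydroxy-2,2-dimethyl-5-(3-methylbut-2-en-1-yl)-2H-chromene-6-carbaldehyde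
Product: 12 (2E)-1-[2-hydroxy-4-(3-methylbut-2-en-1-yloxy)phenyl]-3-[8-hydroxy-2,2-dimethyl-5-(3-methylbut-2-en-1-yl)-2H-chromen-6-yl]prop-2-en-1-one, via aldol adduct 11 (not isolated)
Conditions: KOH (50% aq, excess), EtOH, rt; cold dilute HCl work-up
Reagents that add atoms: none
Why: Hydroxide generates the enolate of 3 (as its phenoxide), which adds to the formyl carbon of 10 to give aldol 11, and E1cB loss of hydroxide then forms the Cβ=Cγ bond of chalcone 12. The closest known reaction type is the Claisen–Schmidt condensation of a 2-hydroxyacetophenone with a benzaldehyde. No ring is closed and no stereocentre remains; the E alkene is the thermodynamic outcome of the reversible elimination. The step needs cross- over self-condensation, which is secured because 10 has no α-hydrogen and 3 is the only enolisable partner. Strong base keeps the 2'-phenoxide in the open chalcone form, so closure to the flavanone should not compete, and the prenyl ether, the prenyl side chain and the chromene double bond are inert to aqueous alkali at room temperature.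

Step 6
Reactants: 12 (2E)-1-[2-hydroxy-4-(3-methylbut-2-en-1-yloxy)phenyl]-3-[8-hydroxy-2,2-dimethyl-5-(3-methylbut-2-en-1-yl)-2H-chromen-6-yl]prop-2-en-1-one
Product: 13 1-[2-hydroxy-4-(3-methylbut-2-en-1-yloxy)phenyl]-3-[8-hydroxy-2,2-dimethyl-5-(3-methylbut-2-en-1-yl)-2H-chromen-6-yl]propan-1-one
Conditions: Na2S2O4, NaHCO3, dioxane–H2O (1:1), 85 °C, Ar
Reagents that add atoms: none
Why: Dithionite conjugate reduction of an enone: the sulfur reductant attacks only the electron-poor chalcone double bond, so the two trisubstituted prenyl alkenes, the allyl aryl ether and the electron-rich chromene alkene should remain.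

Step 7
Reactants: 13 1-[2-hydroxy-4-(3-methylbut-2-en-1-yloxy)phenyl]-3-[8-hydroxy-2,2-dimethyl-5-(3-methylbut-2-en-1-yl)-2H-chromen-6-yl]propan-1-one
Product: 17 6-{3-[2-hydroxy-4-(3-methylbut-2-en-1-yloxy)phenyl]propyl}-2,2-dimethyl-5-(3-methylbut-2-en-1-yl)-2H-chromen-8-ol, via bis(ethyl carbonate) 14 (not isolated), via ortho-quinone methide 15 (not isolated), via aryl ethyl carbonate 16 (not isolated)
Conditions: ClCO2Et, Et3N, THF, 0 °C; then NaBH4, THF–H2O, 0 °C to rt; then aq NaOH, MeOH, rt
Reagents that add atoms: none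
Why: Reductive deoxygenation of an ortho-hydroxyaryl ketone through its ethyl carbonate: borohydride reduces the ketone of 14, the alkoxide takes over the neighbouring carbonate, the freed phenoxide expels it to give ortho-quinone methide 15, a second hydride adds at Cα to give 16, and hydroxide then cleaves the remaining C8 carbonate.

Step 8
Reactants: 17 6-{3-[2-hydroxy-4-(3-methylbut-2-en-1-yloxy)phenyl]propyl}-2,2-dimethyl-5-(3-methylbut-2-en-1-yl)-2H-chromen-8-ol
Product: 19 Kazinol K, via cyclohexadienone 18 (not isolated)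
Conditions: N,N-diethylaniline, 170 °C, sealed tube, Ar
Reagents that add atoms: none
Why: Aromatic Claisen rearrangement ([3,3]-sigmatropic shift) of the aryl prenyl ether: the allyl unit should arrive inverted as the 1,1-dimethylallyl group at C6, the open ortho position, rather than at C2 between the two oxygens, the para position C4 is blocked by the bridge, and dienone 18 enolises to the phenol.

**Compound list**

1 | 2,4-dihydroxyacetophenone | CC(=O)c1ccc(O)cc1O | starting material
2 | prenyl bromide (1-bromo-3-methylbut-2-ene) | CC(C)=CCBr | starting material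
3 | 1-[2-hydroxy-4-(3-methylbut-2-en-1-yloxy)phenyl]ethanone | CC(=O)c1ccc(OCC=C(C)C)cc1O | intermediate
4 | 2-bromo-4,5-dihydroxybenzaldehyde | O=Cc1cc(O)c(O)cc1Br | starting material
5 | 3-chloro-3-methylbut-1-yne | C#CC(C)(C)Cl | starting material
6 | 2-bromo-5-hydroxy-4-(2-methylbut-3-yn-2-yloxy)benzaldehyde | O=Cc1cc(O)c(OC(C)(C)C#C)cc1Br | intermediate
7 | 2-bromo-4,5-dihydroxy-3-(3-methylbuta-1,2-dien-1-yl)benzaldehyde (allenylphenol, not isolated) | O=Cc1cc(O)c(O)c(C=C=C(C)C)c1Br | intermediate
8 | 5-bromo-8-hydroxy-2,2-dimethyl-2H-chromene-6-carbaldehyde | O=Cc1cc(O)c2OC(C)(C)C=Cc2c1Br | intermediate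
9 | prenylboronic acid pinacol ester (4,4,5,5-tetramethyl-2-(3-methylbut-2-en-1-yl)-1,3,2-dioxaborolane) | CC(C)=CCB1OC(C)(C)C(C)(C)O1 | starting material
10 | 8-hydroxy-2,2-dimethyl-5-(3-methylbut-2-en-1-yl)-2H-chromene-6-carbaldehyde | O=Cc1cc(O)c2OC(C)(C)C=Cc2c1CC=C(C)C | intermediate
11 | 3-hydroxy-1-[2-hydroxy-4-(3-methylbut-2-en-1-yloxy)phenyl]-3-[8-hydroxy-2,2-dimethyl-5-(3-methylbut-2-en-1-yl)-2H-chromen-6-yl]propan-1-one (racemic aldol adduct, not isolated) | O=C(CC(O)c1cc(O)c2OC(C)(C)C=Cc2c1CC=C(C)C)c1ccc(OCC=C(C)C)cc1O | intermediate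
12 | (2E)-1-[2-hydroxy-4-(3-methylbut-2-en-1-yloxy)phenyl]-3-[8-hydroxy-2,2-dimethyl-5-(3-methylbut-2-en-1-yl)-2H-chromen-6-yl]prop-2-en-1-one | O=C(/C=C/c1cc(O)c2OC(C)(C)C=Cc2c1CC=C(C)C)c1ccc(OCC=C(C)C)cc1O | intermediate
13 | 1-[2-hydroxy-4-(3-methylbut-2-en-1-yloxy)phenyl]-3-[8-hydroxy-2,2-dimethyl-5-(3-methylbut-2-en-1-yl)-2H-chromen-6-yl]propan-1-one | O=C(CCc1cc(O)c2OC(C)(C)C=Cc2c1CC=C(C)C)c1ccc(OCC=C(C)C)cc1O | intermediate
14 | 2-{3-[8-(ethoxycarbonyloxy)-2,2-dimethyl-5-(3-methylbut-2-en-1-yl)-2H-chromen-6-yl]propanoyl}-5-(3-methylbut-2-en-1-yloxy)phenyl ethyl carbonate (not isolated) | CCOC(=O)Oc1cc(OCC=C(C)C)ccc1C(=O)CCc1cc(OC(=O)OCC)c2OC(C)(C)C=Cc2c1CC=C(C)C | intermediate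
15 | ethyl 2,2-dimethyl-5-(3-methylbut-2-en-1-yl)-6-{3-[4-(3-methylbut-2-en-1-yloxy)-2-oxocyclohexa-3,5-dien-1-ylidene]propyl}-2H-chromen-8-yl carbonate (ortho-quinone methide, not isolated) | O=C1C=C(OCC=C(C)C)C=CC1=CCCc1cc(OC(=O)OCC)c2OC(C)(C)C=Cc2c1CC=C(C)C | intermediate
16 | ethyl 6-{3-[2-hydroxy-4-(3-methylbut-2-en-1-yloxy)phenyl]propyl}-2,2-dimethyl-5-(3-methylbut-2-en-1-yl)-2H-chromen-8-yl carbonate (not isolated) | CCOC(=O)Oc1cc(CCCc2ccc(OCC=C(C)C)cc2O)c(CC=C(C)C)c2C=CC(C)(C)Oc12 | intermediate
17 | 6-{3-[2-hydroxy-4-(3-methylbut-2-en-1-yloxy)phenyl]propyl}-2,2-dimethyl-5-(3-methylbut-2-en-1-yl)-2H-chromen-8-ol | Oc1cc(CCCc2ccc(OCC=C(C)C)cc2O)c(CC=C(C)C)c2C=CC(C)(C)Oc12 | intermediate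
18 | 3-hydroxy-4-{3-[8-hydroxy-2,2-dimethyl-5-(3-methylbut-2-en-1-yl)-2H-chromen-6-yl]propyl}-6-(2-methylbut-3-en-2-yl)cyclohexa-2,4-dien-1-one (racemic, not isolated) | O=C1C=C(O)C(CCCc2cc(O)c3OC(C)(C)C=Cc3c2CC=C(C)C)=CC1C(C)(C)C=C | intermediate
19 | Kazinol K, 4-{3-[8-hydroxy-2,2-dimethyl-5-(3-methylbut-2-en-1-yl)-2H-chromen-6-yl]propyl}-6-(2-methylbut-3-en-2-yl)benzene-1,3-diol | C=CC(C)(C)c1cc(CCCc2cc(O)c3c(c2CC=C(C)C)C=CC(C)(C)O3)c(O)cc1O | target

**Step count and risks**

Total steps: 8. Longest linear sequence: 7 steps (steps 2 to 8, from 4).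

Risk 1 (step 8): the [3,3] shift may lose regiocontrol and deliver the allyl unit to C2 of ring A between the two oxygens, and prolonged heating may degrade the ortho-(1,1-dimethylallyl)phenol by further rearrangement or ring closure onto the neighbouring hydroxyl. The fallback sets out from 17 and uses a steric steering group. Both phenols would be silylated (TBSCl, imidazole, DMF, rt) to the bis(tert-butyldimethylsilyl) ether F1, in which the bulky silyloxy group at C3 of ring A screens C2. Heating (N,N-diethylaniline, 170 °C) should then pass through the cyclohexadienone F2 (not isolated) to the C6-(1,1-dimethylallyl) phenol F3, which still carries both silyl groups. Desilylation (TBAF, AcOH, THF, 0 °C) comes back to the route at 19.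

Risk 2 (step 4): allylic transposition at palladium may give the branched 1,1-dimethylallyl isomer, and oxidative addition may be slow at a bromide flanked on both sides and para to a phenoxide. The fallback sets out from 8 and removes the regiochemical choice. Suzuki–Miyaura coupling with allylboronic acid pinacol ester (Pd(dppf)Cl2, K2CO3, dioxane–H2O, 80 °C) should give 5-allyl-8-hydroxy-2,2-dimethyl-2H-chromene-6-carbaldehyde F4. Olefin cross-metathesis with excess 2-methylbut-2-ene (second-generation Ru–NHC benzylidene catalyst, CH2Cl2, 40 °C) then converts the allyl into the prenyl group and comes back at 10; the hindered cyclic chromene alkene should not take part.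

Risk 3 (step 6): electron transfer to an enone that is deactivated as its phenoxide may be incomplete, the 2'-hydroxychalcone may close to the flavanone in warm weak base, and sulfite may add to the enone. The fallback sets out from 12 and changes to a protected substrate and a hydridic copper reagent. Silylation of both phenols (TBSOTf, 2,6-lutidine, CH2Cl2, 0 °C) should give the bis(tert-butyldimethylsilyl) chalcone F5, which can no longer cyclise or quench a hydride. Conjugate reduction with [(Ph3P)CuH]6 (wet benzene–THF, rt) should give the bis-silyl dihydrochalcone F6, and TBAF/AcOH (THF, 0 °C) comes back at 13.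

**Further compounds**

F1 | step 8 | bis(tert-butyldimethylsilyl) ether of 17 (ring A C3–O and chromene C8–O silylated) | CC(C)(C)[Si](C)(C)Oc1cc(OCC=C(C)C)ccc1CCCc1cc(O[Si](C)(C)C(C)(C)C)c2OC(C)(C)C=Cc2c1CC=C(C)C
F2 | step 8 | 3-(tert-butyldimethylsilyloxy)-4-{3-[8-(tert-butyldimethylsilyloxy)-2,2-dimethyl-5-(3-methylbut-2-en-1-yl)-2H-chromen-6-yl]propyl}-6-(2-methylbut-3-en-2-yl)cyclohexa-2,4-dien-1-one (racemic, not isolated) | CC(C)(C)[Si](C)(C)OC1=CC(=O)C(C(C)(C)C=C)C=C1CCCc1cc(O[Si](C)(C)C(C)(C)C)c2OC(C)(C)C=Cc2c1CC=C(C)C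
F3 | step 8 | bis(tert-butyldimethylsilyl) ether of 19 (ring A C3–O and chromene C8–O silylated, ring A C1–OH free) | CC(C)(C)[Si](C)(C)Oc1cc(O)c(C(C)(C)C=C)cc1CCCc1cc(O[Si](C)(C)C(C)(C)C)c2OC(C)(C)C=Cc2c1CC=C(C)C
F4 | step 4 | 5-allyl-8-hydroxy-2,2-dimethyl-2H-chromene-6-carbaldehyde | O=Cc1cc(O)c2OC(C)(C)C=Cc2c1CC=C
F5 | step 6 | bis(tert-butyldimethylsilyl) ether of chalcone 12 | O=C(/C=C/c1cc(O[Si](C)(C)C(C)(C)C)c2OC(C)(C)C=Cc2c1CC=C(C)C)c1ccc(OCC=C(C)C)cc1O[Si](C)(C)C(C)(C)C
F6 | step 6 | bis(tert-butyldimethylsilyl) ether of dihydrochalcone 13 | O=C(CCc1cc(O[Si](C)(C)C(C)(C)C)c2OC(C)(C)C=Cc2c1CC=C(C)C)c1ccc(OCC=C(C)C)cc1O[Si](C)(C)C(C)(C)C
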